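**Retrosynthesis**
- Desertorin A ← chemoselective 4,4'-di-O-methylation of the tetrahydroxy-6,8'-bicoumarin (9) ← double 4-hydroxycoumarin annulation (carbonate Claisen and lactonisation) of a bis(o-hydroxyacetophenone) biaryl (7).
- 7 ← double Friedel–Crafts acetylation of the "bi-orcinol" tetraol (5) ← BBr3 demethylation of the 2-arylresorcinol (4).
- 4 ← aromatisation of the 2-aryl-5-methylcyclohexane-1,3-dione (3). The hindered tetra-ortho biaryl bond is made here, by a PIFA-mediated dehydrogenative (umpolung) coupling of 5-methylcyclohexane-1,3-dione (2) with 3,5-dimethoxytoluene (1). No aryl halide or boron partner and no aryl–aryl cross-coupling is used.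
- Ring order: benzene ring A is already present in 1. Benzene ring B is created by aromatising the dione. Both pyranone rings are closed last, and the two methyl ethers are installed at the end.
- The 6,8' regiochemistry is programmed by the two coupling sites. The most nucleophilic carbon of 1 (C2, ortho to Me and ortho/para to OMe) becomes coumarin C6. The doubly activated C2 of the dione becomes C8'.

**Assumption:** the target SMILES has no stereodescriptors. It has no stereocentres, and the tetra-ortho-substituted biaryl axis is taken as unspecified (racemic or rapidly interconverting). No asymmetric step is therefore needed. Compounds 1, 2, 6, 8 and 10 are commercial.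

---

**Step 1**
Reactants: 1 (3,5-dimethoxytoluene); 2 (5-methylcyclohexane-1,3-dione)
Product: 3 (2-(2,4-dimethoxy-6-methylphenyl)-5-methylcyclohexane-1,3-dione, isolated as its enol)
Conditions: 1 (3 equiv), 2 (1 equiv), PIFA (1.2 equiv), HFIP, 0 °C → rt, 2 h
Reagents that add atoms: none (PIFA, O=C(OI(c1ccccc1)OC(=O)C(F)(F)F)C(F)(F)F, is only the oxidant)
Why: Oxidation of the dione enol (or of the arene to its radical cation) gives an electrophilic C2 that is attacked by C2 of 1. Ring A is thereby linked at the carbon that becomes coumarin C6, and ring B at the carbon between the two future oxygens, C8'. No stereocentre forms; the axis is not yet formed. Proposed new method: a Kita-type PIFA/HFIP cross-dehydrogenative coupling (closest known reaction: iodine(III) enolonium or arene radical-cation coupling with 1,3-dicarbonyls), used to build a 2,6-disubstituted aryl–dione bond. Excess arene and one equivalent of oxidant limit over-oxidation and O-arylation.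

**Step 2**
Reactants: 3
Product: 4 (2-(2,4-dimethoxy-6-methylphenyl)-5-methylbenzene-1,3-diol)
Conditions: 10% Pd/C (20 wt%), Ph2O, 190 °C, 3 h, N2 sweep
Reagents that add atoms: none
Why: Pd-catalysed dehydrogenative aromatisation of a cyclohexane-1,3-dione (loss of H2) gives the resorcinol. The aromatic ring, the Me/OH pattern and the biaryl bond all survive, and the tetra-ortho biaryl is set in the least hindered, non-aromatic state.

**Step 3**
Reactants: 4
Product: 5 (2-(2,4-dihydroxy-6-methylphenyl)-5-methylbenzene-1,3-diol, the tetraol)
Conditions: BBr3 (6 equiv), CH2Cl2, −78 °C → rt, 12 h; MeOH quench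
Reagents that add atoms: none (the methyl groups leave as MeBr)
Why: BBr3 cleaves aryl methyl ethers (Lewis-acid O-demethylation). The free phenols of ring B and the biaryl bond are unaffected.

**Step 4**
Reactants: 5; 6 (acetic acid)
Product: 7 (1,1'-[biaryl] bis-ketone: ring A 5-acetyl-2,4-dihydroxy-6-methylphenyl on ring B 4-acetyl-1,3-dihydroxy-5-methylphenyl)
Conditions: AcOH (6 equiv), BF3·OEt2 (10 equiv), 90 °C, 6 h
Reagents that add atoms: acetic acid, CC(=O)O
Why: BF3/AcOH C-acetylation (Friedel–Crafts/Hoesch type) of orcinol-type rings occurs at C4, which is ortho to Me and OH and para to the other OH, not at the hindered position between the two OH groups. In ring B the C2 position is already blocked, so only the required site remains; in ring A the desired site is favoured electronically. Product ketones are chelated to boron, which limits over-acylation. No stereochemistry is involved.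

**Step 5**
Reactants: 7; 8 (diethyl carbonate)
Product: 9 (4,7,4',7'-tetrahydroxy-5,5'-dimethyl-6,8'-bicoumarin)
Conditions: NaH (12 equiv), (EtO)2CO (8 equiv), PhMe, 110 °C, 8 h; then 1 M HCl
Reagents that add atoms: diethyl carbonate, CCOC(=O)OCC (supplies the C2 carbonyl of each lactone)
Why: Carbonate Claisen acylation of each methyl ketone gives a β-keto ester, and the ortho phenoxide lactonises onto it to give the 4-hydroxycoumarin (the standard 2-hydroxyacetophenone to 4-hydroxycoumarin route). Only the phenol ortho to each acetyl can close the six-membered ring, so regiochemistry is fixed. The 7-OH groups remain as phenoxides.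

**Step 6**
Reactants: 9; 10 (TMS-diazomethane)
Product: 11 (desertorin A)
Conditions: TMSCHN2 (2.4 equiv), MeOH–PhMe (1:3), 0 °C → rt, 4 h
Reagents that add atoms: TMS-diazomethane, C[Si](C)(C)C=[N+]=[N-] (supplies the two OCH3 groups)
Why: Diazomethane-type O-methylation follows acidity. The vinylogous-acid 4-OH groups (pKa about 4–5) are methylated, while the more hindered, less acidic 7-OH groups next to the biaryl axis remain free. This gives the two 4-OMe groups of the target, and the biaryl axis is unchanged.

---

**Compound list**

| # | Name | SMILES | Role |
|---|---|---|---|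
| 1 | 3,5-dimethoxytoluene | COc1cc(C)cc(OC)c1 | starting material |
| 2 | 5-methylcyclohexane-1,3-dione | CC1CC(=O)CC(=O)C1 | starting material |
| 3 | 2-(2,4-dimethoxy-6-methylphenyl)-5-methylcyclohexane-1,3-dione | COc1cc(OC)c(C2C(=O)CC(C)CC2=O)c(C)c1 | intermediate |
| 4 | 2-(2,4-dimethoxy-6-methylphenyl)-5-methylbenzene-1,3-diol | Cc1cc(O)c(-c2c(C)cc(OC)cc2OC)c(O)c1 | intermediate |
| 5 | 2-(2,4-dihydroxy-6-methylphenyl)-5-methylbenzene-1,3-diol | Cc1cc(O)c(-c2c(C)cc(O)cc2O)c(O)c1 | intermediate |
| 6 | acetic acid | CC(=O)O | starting material (reagent) |
| 7 | bis-acetyl tetrahydroxy biaryl | CC(=O)c1c(C)c(-c2c(O)cc(C)c(C(C)=O)c2O)c(O)cc1O | intermediate |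
| 8 | diethyl carbonate | CCOC(=O)OCC | starting material (reagent) |
| 9 | 4,7,4',7'-tetrahydroxy-5,5'-dimethyl-6,8'-bicoumarin | Oc1cc(=O)oc2cc(O)c(-c3c(O)cc(C)c4c(O)cc(=O)oc34)c(C)c12 | intermediate |
| 10 | TMS-diazomethane | C[Si](C)(C)C=[N+]=[N-] | starting material (reagent) |
| 11 | desertorin A | COc1cc(=O)oc2cc(O)c(-c3c(O)cc(C)c4c(OC)cc(=O)oc34)c(C)c12 | target |

**Total step count:** 6. **Longest linear sequence:** 6 steps (1 → 3 → 4 → 5 → 7 → 9 → 11).

**Three steps most likely to fail**
1. **Step 1 (oxidative dione–arene coupling).** Risks are O-arylation, arene homocoupling, over-oxidation, and steric strain in forming the 2,6-disubstituted aryl–dione bond. Fallback: change to a pre-functionalised coupling. Brominate 1 with NBS to give 2-bromo-3,5-dimethoxytoluene, then do a Pd-catalysed α-arylation of 2 (Pd2(dba)3, a bulky biaryl-phosphine ligand, K3PO4, dioxane, 100 °C), and continue with step 2.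
2. **Step 5 (double carbonate annulation on a tetra-phenol).** Risks are poor solubility of the polyanion, incomplete double cyclisation, and carbonate formation at the free phenols. Fallback: skip steps 4 and 5 and build both 4-hydroxycoumarins directly from tetraol 5 by a Pechmann-type malonic acid condensation (malonic acid, ZnCl2, POCl3, 70 °C), accepting a regiochemistry check at ring A.
3. **Step 4 (double regioselective C-acetylation).** Risks are acylation at the position between the two OH groups, mono- versus bis-acylation, and the hindered biaryl. Fallback: use a different mechanism. Peracetylate 5 (Ac2O, pyridine), then do a double Fries rearrangement (AlCl3, PhCl, 120 °C) to set the o-hydroxyacetophenones.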